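The trans C1-OH/C6-OH pair of the cyclohexene ring, with C1–O cis to C2–O, is traced to a C1–C6 oxirane lying on the face of the C2 oxygen and opened at allylic C6 at the very end. The key step is a vanadium-catalysed epoxidation steered by the free C2 hydroxyl: in one operation it forms both C–O bonds, closes the oxirane, sets C1 and C6 and picks C1=C6 over C4=C5, because that hydroxyl is allylic only to C1=C6 of the diene ring. Its precursor is a cyclohexa-1,3-diene made from a microbial bromobenzene cis-dihydrodiol: C2-OH free, C3-O silylated, C1 carrying CH2OBz. C3 is inverted later by Mitsunobu benzoylation.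

Key step: step 4

Remark: atoms are numbered as in the target (C1 quaternary carbinol bearing C7H2OBz, C2 acetoxy carbon, C3 benzoyloxy carbon, C4=C5, C6 secondary carbinol). "Upper face" is the face of C1-OH and C2-OAc. In the 7-oxabicyclo[4.1.0]heptene names C1–C6 keep these numbers. Commercial 1 is taken as the free, dry diol.

Step 1
Reactants: 1 (1S,2S)-3-bromocyclohexa-3,5-diene-1,2-diol; 2 tert-butyl(chloro)dimethylsilane (TBSCl)
Product: 3 (1S,6S)-2-bromo-6-[(tert-butyldimethylsilyl)oxy]cyclohexa-2,4-dien-1-ol (C3-O-TBS, C2-OH free, both on the upper face)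
Conditions: TBSCl (1.05 equiv), imidazole (2.2 equiv), DMF, −20 → 0 °C
Reagents that add atoms: TBSCl, CC(C)(C)[Si](C)(C)Cl
Why: Imidazole-promoted silylation; the hydroxyl next to the brominated alkene carbon is the more hindered and less nucleophilic one, so the bulky silyl chloride should take the distal allylic hydroxyl at low temperature, and no stereocentre is touched.

Step 2
Reactants: 3 (1S,6S)-2-bromo-6-[(tert-butyldimethylsilyl)oxy]cyclohexa-2,4-dien-1-ol; 4 (tributylstannyl)methanol
Product: 5 (1R,6S)-6-[(tert-butyldimethylsilyl)oxy]-2-(hydroxymethyl)cyclohexa-2,4-dien-1-ol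
Conditions: Bu3SnCH2OH (1.3 equiv), Pd(PPh3)4 (5 mol %), 1,4-dioxane (degassed, dilute), 80 °C, dark
Reagents that add atoms: (tributylstannyl)methanol, OC[Sn](CCCC)(CCCC)CCCC
Why: Migita–Kosugi–Stille coupling; zerovalent palladium inserts into the alkenyl C–Br bond, the α-oxygenated CH2OH group transfers from tin in preference to butyl, and reductive elimination forms C1–C7 without touching C2 or C3 (the descriptor at C2 changes only because the priorities change).

Step 3
Reactants: 5 (1R,6S)-6-[(tert-butyldimethylsilyl)oxy]-2-(hydroxymethyl)cyclohexa-2,4-dien-1-ol; 6 benzoyl chloride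
Product: 7 [(5S,6R)-5-[(tert-butyldimethylsilyl)oxy]-6-hydroxycyclohexa-1,3-dien-1-yl]methyl benzoate
Conditions: BzCl (1.05 equiv), 2,4,6-collidine (2 equiv), CH2Cl2, −78 → −40 °C
Reagents that add atoms: benzoyl chloride, O=C(Cl)c1ccccc1
Why: Kinetically controlled acylation; with a hindered pyridine base at low temperature the unhindered primary allylic C7 hydroxyl should react far faster than the C2 hydroxyl, which sits between the substituted alkene carbon and the silyloxy carbon.

Step 4
Reactants: 7 [(5S,6R)-5-[(tert-butyldimethylsilyl)oxy]-6-hydroxycyclohexa-1,3-dien-1-yl]methyl benzoate; 8 tert-butyl hydroperoxide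
Product: 9 [(1S,2S,3S,6R)-3-[(tert-butyldimethylsilyl)oxy]-2-hydroxy-7-oxabicyclo[4.1.0]hept-4-en-1-yl]methyl benzoate (oxirane oxygen, C2-OH and C3-OTBS all on the upper face)
Conditions: VO(acac)2 (5 mol %), t-BuOOH (5.5 M in decane, 1.3 equiv), 2,6-lutidine (0.2 equiv), toluene, 0 °C
Reagents that add atoms: tert-butyl hydroperoxide, CC(C)(C)OO
Why: t-BuOOH oxidises VO(acac)2 to a pentavalent vanadium ester, which takes up the C2 alkoxide and a tert-butylperoxide ligand and then passes the vanadium-bound peroxide oxygen to the alkene held beside it. The closest known reaction type is the vanadium-catalysed, hydroxyl-directed epoxidation of cyclic allylic alcohols, which is established for dienols and gives cis-epoxy alcohols from cyclohex-2-enols. The oxirane is closed by a concerted, suprafacial transfer of one oxygen atom to C1 and C6 (a [2+1] addition inside the metal template, not a stepwise exo or endo cyclisation). C1 and C6 are both set by the existing C2 stereocentre: the O–V–O tether reaches only the face on which the C2 oxygen stands, and the C1 substituent pushes that C–O bond pseudoaxial, the geometry the template needs. The step needs site selectivity (C1=C6, not C4=C5) and facial selectivity; both come from the one free hydroxyl, which is allylic to the trisubstituted C1=C6 but one carbon further from C4=C5, while the C3 silyl ether and the C7 benzoate do not bind vanadium. Low temperature, anhydrous oxidant and a little hindered base keep the medium neutral so that neither the dienol nor the vinyl oxirane should ionise.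

Step 5
Reactants: 9 [(1S,2S,3S,6R)-3-[(tert-butyldimethylsilyl)oxy]-2-hydroxy-7-oxabicyclo[4.1.0]hept-4-en-1-yl]methyl benzoate; 10 acetic anhydride
Product: 11 [(1R,2S,3S,6R)-2-acetoxy-3-[(tert-butyldimethylsilyl)oxy]-7-oxabicyclo[4.1.0]hept-4-en-1-yl]methyl benzoate
Conditions: Ac2O (2 equiv), pyridine, DMAP (5 mol %), CH2Cl2, 0 °C → rt
Reagents that add atoms: acetic anhydride, CC(=O)OC(C)=O
Why: DMAP-catalysed acylation of the remaining secondary hydroxyl; only the O–H bond reacts, so C2 is retained, and the cis relation of C2–O to the oxirane oxygen rules out Payne rearrangement (the C1 descriptor changes through priorities only).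

Step 6
Reactants: 11 [(1R,2S,3S,6R)-2-acetoxy-3-[(tert-butyldimethylsilyl)oxy]-7-oxabicyclo[4.1.0]hept-4-en-1-yl]methyl benzoate
Product: 12 [(1R,2S,3S,6R)-2-acetoxy-3-hydroxy-7-oxabicyclo[4.1.0]hept-4-en-1-yl]methyl benzoate
Conditions: TBAF (1.5 equiv), AcOH (1.8 equiv), THF, 0 °C → rt
Reagents that add atoms: none
Why: Fluoride-induced Si–O cleavage; the acetic acid buffer protonates the C3 alkoxide as it forms, which should suppress migration of the neighbouring cis acetate, and at this acidity neither fluoride nor acetate opens the oxirane.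

Step 7
Reactants: 12 [(1R,2S,3S,6R)-2-acetoxy-3-hydroxy-7-oxabicyclo[4.1.0]hept-4-en-1-yl]methyl benzoate; 13 benzoic acid
Product: 14 [(1R,2S,3R,6R)-2-acetoxy-3-(benzoyloxy)-7-oxabicyclo[4.1.0]hept-4-en-1-yl]methyl benzoate (C3 benzoate now on the lower face)
Conditions: PPh3 (1.5 equiv), DIAD (1.5 equiv), BzOH (1.5 equiv), THF, 0 °C → rt
Reagents that add atoms: benzoic acid, O=C(O)c1ccccc1
Why: Mitsunobu reaction; the allylic C3 hydroxyl is activated as its alkoxyphosphonium ion and displaced by benzoate in an SN2 step from the lower face, which inverts C3 (S to R) and installs the ring benzoate, while the cis C2 acetate cannot reach the rear of C3 and the oxirane is inert to these neutral conditions.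

Step 8
Reactants: 14 [(1R,2S,3R,6R)-2-acetoxy-3-(benzoyloxy)-7-oxabicyclo[4.1.0]hept-4-en-1-yl]methyl benzoate; 15 water
Product: 16 [(1R,2S,3R,6S)-2-acetoxy-3-(benzoyloxy)-1,6-dihydroxycyclohex-4-en-1-yl]methyl benzoate (HY-N2634)
Conditions: HClO4 (0.1 M aq., 0.2 equiv), THF/H2O (3:1), 0 °C → rt
Reagents that add atoms: water, O
Why: Specific-acid-catalysed anti opening of a cyclic vinyl oxirane; in the protonated oxirane the allylic C6–O bond is weakened while the C1–O bond is held by the two β-acyloxy groups, so water should attack C6 from the lower face with inversion (C6 becomes S) and C1 keeps its oxygen on the upper face (R), giving the trans-diol without ester hydrolysis in the dilute acid.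

Compound list
1 | (1S,2S)-3-bromocyclohexa-3,5-diene-1,2-diol | O[C@H]1[C@@H](O)C=CC=C1Br | starting material
2 | tert-butyl(chloro)dimethylsilane | CC(C)(C)[Si](C)(C)Cl | starting material
3 | (1S,6S)-2-bromo-6-[(tert-butyldimethylsilyl)oxy]cyclohexa-2,4-dien-1-ol | O[C@H]1[C@@H](O[Si](C)(C)C(C)(C)C)C=CC=C1Br | intermediate
4 | (tributylstannyl)methanol | OC[Sn](CCCC)(CCCC)CCCC | starting material
5 | (1R,6S)-6-[(tert-butyldimethylsilyl)oxy]-2-(hydroxymethyl)cyclohexa-2,4-dien-1-ol | O[C@H]1[C@@H](O[Si](C)(C)C(C)(C)C)C=CC=C1CO | intermediate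
6 | benzoyl chloride | O=C(Cl)c1ccccc1 | starting material
7 | [(5S,6R)-5-[(tert-butyldimethylsilyl)oxy]-6-hydroxycyclohexa-1,3-dien-1-yl]methyl benzoate | O[C@H]1[C@@H](O[Si](C)(C)C(C)(C)C)C=CC=C1COC(=O)c1ccccc1 | intermediate
8 | tert-butyl hydroperoxide | CC(C)(C)OO | starting material
9 | [(1S,2S,3S,6R)-3-[(tert-butyldimethylsilyl)oxy]-2-hydroxy-7-oxabicyclo[4.1.0]hept-4-en-1-yl]methyl benzoate | O[C@H]1[C@@H](O[Si](C)(C)C(C)(C)C)C=C[C@H]2O[C@@]12COC(=O)c1ccccc1 | intermediate
10 | acetic anhydride | CC(=O)OC(C)=O | starting material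
11 | [(1R,2S,3S,6R)-2-acetoxy-3-[(tert-butyldimethylsilyl)oxy]-7-oxabicyclo[4.1.0]hept-4-en-1-yl]methyl benzoate | CC(=O)O[C@H]1[C@@H](O[Si](C)(C)C(C)(C)C)C=C[C@H]2O[C@@]12COC(=O)c1ccccc1 | intermediate
12 | [(1R,2S,3S,6R)-2-acetoxy-3-hydroxy-7-oxabicyclo[4.1.0]hept-4-en-1-yl]methyl benzoate | CC(=O)O[C@H]1[C@@H](O)C=C[C@H]2O[C@@]12COC(=O)c1ccccc1 | intermediate
13 | benzoic acid | O=C(O)c1ccccc1 | starting material
14 | [(1R,2S,3R,6R)-2-acetoxy-3-(benzoyloxy)-7-oxabicyclo[4.1.0]hept-4-en-1-yl]methyl benzoate | CC(=O)O[C@H]1[C@H](OC(=O)c2ccccc2)C=C[C@H]2O[C@@]12COC(=O)c1ccccc1 | intermediate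
15 | water | O | starting material
16 | [(1R,2S,3R,6S)-2-acetoxy-3-(benzoyloxy)-1,6-dihydroxycyclohex-4-en-1-yl]methyl benzoate (HY-N2634) | CC(=O)O[C@H]1[C@H](OC(=O)c2ccccc2)C=C[C@H](O)[C@]1(O)COC(=O)c1ccccc1 | target

Total step count: 8. Longest linear sequence: 8 steps (from 1 to 16).

Steps most likely to fail

1. Step 4 (key epoxidation). The dienol may lose water or silanol and aromatise, the C2 carbinol may be oxidised to a dienone that tautomerises to a phenol, or oxygen may be delivered with poor site or facial control. The fallback sets out from 5 and comes back at 9. A Katsuki–Sharpless epoxidation anchored on the primary C7 hydroxyl of 5 (Ti(OiPr)4, D-(−)-diisopropyl tartrate, t-BuOOH, 4 Å molecular sieves, CH2Cl2, −20 °C) should give (1S,2S,3S,6R)-3-[(tert-butyldimethylsilyl)oxy]-1-(hydroxymethyl)-7-oxabicyclo[4.1.0]hept-4-en-2-ol F1. Here the face is chosen by the tartrate: the D antipode is the one the face rule assigns to the upper face of C1=C6, which the C2 hydroxyl also favours, so reagent and substrate control are matched. The medium is an alkoxide-buffered one at −20 °C. Benzoylation of the primary hydroxyl of F1 (BzCl, 2,4,6-collidine, CH2Cl2, −78 °C) then gives 9.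

2. Step 8 (oxirane opening). Hydration may be neither regio- nor stereospecific: water may enter at C4 in the conjugate sense, a free allyl cation may collapse to the cis-diol, or the C7 benzoyl group may travel to O6 through a cyclic acyloxonium ion. The fallback sets out from 14 and comes back at 16. Buffered formolysis (HCO2H, HCO2Na, 0 °C → rt) supplies the nucleophile at solvent concentration, so capture at C6 should be bimolecular and anti, as in the classical peracid trans-hydroxylation sequence, giving [(1R,2S,3R,6S)-2-acetoxy-3-(benzoyloxy)-6-(formyloxy)-1-hydroxycyclohex-4-en-1-yl]methyl benzoate F2. The formate is then removed under conditions too mild for acetate or benzoate (KHCO3 (cat.), MeOH, 0 °C), which gives 16.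

3. Step 2 (hydroxymethylation). Transfer of the CH2OH group may be too slow at a temperature the diene tolerates, so that butyl transfer, protodebromination, Diels–Alder dimerisation or dehydrative aromatisation take over. The fallback sets out from 3 and comes back at 5. The C7 carbon is brought in as carbon monoxide: methoxycarbonylation of 3 (PdCl2(PPh3)2 (5 mol %), CO (1 atm), MeOH, Et3N, DMF, 50 °C) should give methyl (5S,6R)-5-[(tert-butyldimethylsilyl)oxy]-6-hydroxycyclohexa-1,3-diene-1-carboxylate F3, a diene stabilised by conjugation with the ester. Reduction with i-Bu2AlH (3.2 equiv, CH2Cl2, −78 °C) then gives 5.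

Further compounds
F1 | step 4 | (1S,2S,3S,6R)-3-[(tert-butyldimethylsilyl)oxy]-1-(hydroxymethyl)-7-oxabicyclo[4.1.0]hept-4-en-2-ol | O[C@H]1[C@@H](O[Si](C)(C)C(C)(C)C)C=C[C@H]2O[C@@]12CO
F2 | step 8 | [(1R,2S,3R,6S)-2-acetoxy-3-(benzoyloxy)-6-(formyloxy)-1-hydroxycyclohex-4-en-1-yl]methyl benzoate | CC(=O)O[C@H]1[C@H](OC(=O)c2ccccc2)C=C[C@H](OC=O)[C@]1(O)COC(=O)c1ccccc1
F3 | step 2 | methyl (5S,6R)-5-[(tert-butyldimethylsilyl)oxy]-6-hydroxycyclohexa-1,3-diene-1-carboxylate | O[C@H]1[C@@H](O[Si](C)(C)C(C)(C)C)C=CC=C1C(=O)OC
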